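**Retrosynthetic overview**
1. 22 ⇐ 21: the last step forms the phenol C(aryl)–O bond by Pd-catalysed hydroxylation of an aryl bromide (the same pot hydrolyses the ester); the bromine is carried from 1 as the masked phenol.
2. 21 ⇐ 17: the C3 ketone becomes the isopropylidene group through a spiro-β-lactone (C–O ring closure, then loss of CO2).
3. 17 ⇐ 12: conjugate methylation sets C5 (cis ring fusion), then Michael addition of the enolate to methyl acrylate sets C4.
4. 12 ⇐ 6 + 7 + 9: conjugate benzylation builds the C9 quaternary centre; a Robinson-type annulation closes ring A (formed last) onto ring B.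
5. Ring B comes from 3 (Birch reduction, then enantioselective isomerisation sets C8, which relays to C9, C10, C5 and C4); the arene is bought as 1.

Assumption and convention: decalin locants are ring A = C1, C2, C3 (isopropylidene), C4 (propanoic acid chain), C5 (angular methyl), C10 (ring-fusion H) and ring B = C5–C10 with C8 (methyl) and C9 (methyl, arylmethyl); the target is (4S,5R,8R,9S,10S) in these locants, and the named starting materials are taken as catalogue compounds.

**Route**

Step 1
Reactants: 1 2-bromo-5-methoxy-1,3-dimethylbenzene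
Product: 2 2-bromo-1-(bromomethyl)-5-methoxy-3-methylbenzene
Conditions: NBS (1.0 equiv), AIBN (5 mol%), PhCF3, 80 °C
Reagents that add atoms: N-bromosuccinimide, O=C1CCC(=O)N1Br
Why: Wohl–Ziegler radical benzylic bromination; the two methyl groups are equivalent, so mono-bromination needs only stoichiometry control, and the ring bromine survives as the masked phenol oxygen.

Step 2
Reactants: 3 4-methoxy-1,2-dimethylbenzene
Product: 5 3,4-dimethylcyclohex-3-en-1-one, via Birch diene 4 (not isolated)
Conditions: Li, NH3(l), THF, t-BuOH, −78 to −33 °C; then (CO2H)2, MeOH/H2O, 20 °C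
Reagents that add atoms: water, O
Why: Birch reduction gives the 2,5-dihydroanisole, and mild oxalic acid hydrolysis of the enol ether stops at the achiral β,γ-unsaturated ketone without conjugation.

Step 3
Reactants: 5 3,4-dimethylcyclohex-3-en-1-one
Product: 6 (4R)-3,4-dimethylcyclohex-2-en-1-one
Conditions: cinchona-derived 9-amino-9-deoxy-epi primary amine catalyst (10 mol%, the pseudoenantiomer that gives (R)-6), 2-nitrobenzoic acid (20 mol%), toluene, 0 °C
Reagents that add atoms: none
Why: Enantioselective β,γ to α,β olefin isomerisation by cooperative iminium–base catalysis; the dienamine of 5 is protonated at the γ-carbon on one face by the catalyst ammonium unit, which sets C8, the only stereocentre not relayed from another.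

Step 4
Reactants: 2 2-bromo-1-(bromomethyl)-5-methoxy-3-methylbenzene; 6 (4R)-3,4-dimethylcyclohex-2-en-1-one
Product: 8 {[(3S,4R)-3-[(2-bromo-5-methoxy-3-methylphenyl)methyl]-3,4-dimethylcyclohex-1-en-1-yl]oxy}trimethylsilane, via benzylic Grignard reagent 7 (not isolated)
Conditions: Mg, Et2O, 0 °C (slow addition of 2); then 6, CuBr·SMe2 (10 mol%), Me3SiCl (2 equiv), THF, −78 °C; Et3N, cold NaHCO3 work-up
Reagents that add atoms: chlorotrimethylsilane, C[Si](C)(C)Cl
Why: Copper-catalysed, silyl-chloride-accelerated conjugate addition of a Grignard reagent to a β,β-disubstituted enone; the nucleophile enters anti to the C8 methyl group, giving the C9 quaternary centre with the arylmethyl group trans to that methyl, and the enolate is trapped regiospecifically on the C10 side.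

Step 5
Reactants: 8 {[(3S,4R)-3-[(2-bromo-5-methoxy-3-methylphenyl)methyl]-3,4-dimethylcyclohex-1-en-1-yl]oxy}trimethylsilane; 9 but-3-en-2-one
Product: 12 (4aR,5S,6R)-5-[(2-bromo-5-methoxy-3-methylphenyl)methyl]-5,6-dimethyl-4,4a,5,6,7,8-hexahydronaphthalen-2(3H)-one, via silyl enol ether adduct 10 (not isolated), via 1,5-diketone 11 (not isolated)
Conditions: HNTf2 (2 mol%), CH2Cl2, −78 °C; then MeOH, KOH (0.3 equiv), 0 to 20 °C, short reaction time
Reagents that add atoms: none
Why: Mukaiyama–Michael addition followed by intramolecular aldol condensation (Robinson annulation) closes ring A; the C10–C1 bond forms axially, anti to the pseudoaxial C9 methyl and away from the C8 methyl, so H-10 ends up cis to the C9 methyl under kinetic control, and mild base with a short contact time is used to avoid γ-epimerisation at C10.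

Step 6
Reactants: 12 (4aR,5S,6R)-5-[(2-bromo-5-methoxy-3-methylphenyl)methyl]-5,6-dimethyl-4,4a,5,6,7,8-hexahydronaphthalen-2(3H)-one
Product: 13 {[(4aS,5S,6R,8aR)-5-[(2-bromo-5-methoxy-3-methylphenyl)methyl]-5,6,8a-trimethyl-3,4,4a,5,6,7,8,8a-octahydronaphthalen-2-yl]oxy}trimethylsilane
Conditions: CuI, MeLi (2 equiv per Cu), Et2O, 0 °C; then 12, Me3SiCl, −78 to −20 °C; Et3N, pentane work-up
Reagents that add atoms: methyllithium, [Li]C; chlorotrimethylsilane, C[Si](C)(C)Cl
Why: Cuprate 1,4-addition to the octalone with in situ silylation; methyl is delivered to C5 on the face of H-10 because the other face is blocked by the axial arylmethyl group on C9, which gives the cis-fused decalin and fixes the enolate as the C3–C4 silyl enol ether.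

Step 7
Reactants: 13 {[(4aS,5S,6R,8aR)-5-[(2-bromo-5-methoxy-3-methylphenyl)methyl]-5,6,8a-trimethyl-3,4,4a,5,6,7,8,8a-octahydronaphthalen-2-yl]oxy}trimethylsilane; 14 methyl prop-2-enoate
Product: 17 methyl 3-[(1S,4aS,5S,6R,8aR)-5-[(2-bromo-5-methoxy-3-methylphenyl)methyl]-5,6,8a-trimethyl-2-oxodecahydronaphthalen-1-yl]propanoate, via lithium enolate 15 (not isolated), via lithium ester enolate 16 (not isolated)
Conditions: MeLi (1.05 equiv), THF, 0 °C; then 14 (1.1 equiv), −78 °C, 15 min; AcOH, −78 °C
Reagents that add atoms: none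
Why: Michael addition of a regiospecifically unmasked lithium enolate to an acrylate; C4 is attacked on the convex face of the cis-decalin enolate (axial, anti to the C5–C6 bond), so the chain ends up cis to the angular methyl, and the cold acidic quench prevents equilibration of this kinetic C4 epimer.

Step 8
Reactants: 17 methyl 3-[(1S,4aS,5S,6R,8aR)-5-[(2-bromo-5-methoxy-3-methylphenyl)methyl]-5,6,8a-trimethyl-2-oxodecahydronaphthalen-1-yl]propanoate; 18 2-bromo-2-methylpropanoyl bromide
Product: 21 methyl 3-[(1S,4aS,5S,6R,8aR)-5-[(2-bromo-5-methoxy-3-methylphenyl)methyl]-5,6,8a-trimethyl-2-(propan-2-ylidene)decahydronaphthalen-1-yl]propanoate, via dimethylketene 19 (not isolated), via spiro-β-lactone 20 (not isolated)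
Conditions: activated Zn dust (3 equiv), 18 (2.5 equiv, slow addition), THF/EtOAc, 0 to 25 °C; then filtration, toluene, SiO2, 110 °C
Reagents that add atoms: none
Why: Proposed new method: zinc debrominates 18 to dimethylketene 19 and ZnBr2 in the presence of 17, the ZnBr2 activates the hindered C3 ketone, the nucleophilic ketene terminus forms the C3–C bond and the zinc alkoxide closes onto the acylium carbon (C–O bond) to give spiro-β-lactone 20 under non-basic conditions that leave the epimerisable C4 centre and the ester alone, and heating then expels CO2 by [2+2] cycloreversion so that the double bond can only form between C3 and the CMe2 carbon; the closest known reaction types are the zinc-dehalogenation route to ketenes, Lewis-acid-promoted ketene–carbonyl [2+2] cycloadditions (dichloroketene with ketones) and thermal β-lactone decarboxylation, which have not been combined into one tandem isopropylidenation of an unactivated, α-branched ketone.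

Step 9
Reactants: 21 methyl 3-[(1S,4aS,5S,6R,8aR)-5-[(2-bromo-5-methoxy-3-methylphenyl)methyl]-5,6,8a-trimethyl-2-(propan-2-ylidene)decahydronaphthalen-1-yl]propanoate
Product: 22 3-[(1S,4aS,5S,6R,8aR)-5-[(2-hydroxy-5-methoxy-3-methylphenyl)methyl]-5,6,8a-trimethyl-2-(propan-2-ylidene)decahydronaphthalen-1-yl]propanoic acid
Conditions: Pd2(dba)3 (2 mol%), tBuXPhos (8 mol%), KOH (5 equiv), 1,4-dioxane/H2O (1:1), degassed, 100 °C; then 1 M HCl to pH 3
Reagents that add atoms: potassium hydroxide, [K+].[OH-]
Why: Palladium-catalysed C–O cross-coupling of the aryl bromide with hydroxide forms the phenol C–O bond (the bulky biaryl phosphine promotes C–O reductive elimination at the di-ortho-substituted aryl), the same aqueous KOH saponifies the methyl ester, and no stereocentre is touched.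

**Compound list**
1 | 2-bromo-5-methoxy-1,3-dimethylbenzene (4-bromo-3,5-dimethylanisole) | COc1cc(C)c(Br)c(C)c1 | starting material
2 | 2-bromo-1-(bromomethyl)-5-methoxy-3-methylbenzene | COc1cc(C)c(Br)c(CBr)c1 | intermediate
3 | 4-methoxy-1,2-dimethylbenzene (3,4-dimethylanisole) | COc1ccc(C)c(C)c1 | starting material
4 | 1-methoxy-4,5-dimethylcyclohexa-1,4-diene | COC1=CCC(C)=C(C)C1 | intermediate
5 | 3,4-dimethylcyclohex-3-en-1-one | CC1=C(C)CC(=O)CC1 | intermediate
6 | (4R)-3,4-dimethylcyclohex-2-en-1-one | C[C@@H]1CCC(=O)C=C1C | intermediate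
7 | (2-bromo-5-methoxy-3-methylbenzyl)magnesium bromide | COc1cc(C)c(Br)c(C[Mg]Br)c1 | intermediate
8 | {[(3S,4R)-3-[(2-bromo-5-methoxy-3-methylphenyl)methyl]-3,4-dimethylcyclohex-1-en-1-yl]oxy}trimethylsilane | COc1cc(C)c(Br)c(C[C@]2(C)C=C(O[Si](C)(C)C)CC[C@H]2C)c1 | intermediate
9 | but-3-en-2-one (methyl vinyl ketone) | CC(=O)C=C | starting material
10 | (2S,3S,4R)-3-[(2-bromo-5-methoxy-3-methylphenyl)methyl]-3,4-dimethyl-2-[3-(trimethylsilyloxy)but-2-en-1-yl]cyclohexan-1-one (enol ether geometry not defined) | COc1cc(C)c(Br)c(C[C@]2(C)[C@@H](C(=O)CC[C@H]2C)CC=C(C)O[Si](C)(C)C)c1 | intermediate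
11 | (2S,3S,4R)-3-[(2-bromo-5-methoxy-3-methylphenyl)methyl]-3,4-dimethyl-2-(3-oxobutyl)cyclohexan-1-one | COc1cc(C)c(Br)c(C[C@]2(C)[C@@H](C(=O)CC[C@H]2C)CCC(C)=O)c1 | intermediate
12 | (4aR,5S,6R)-5-[(2-bromo-5-methoxy-3-methylphenyl)methyl]-5,6-dimethyl-4,4a,5,6,7,8-hexahydronaphthalen-2(3H)-one | COc1cc(C)c(Br)c(C[C@]2(C)[C@@H]3CCC(=O)C=C3CC[C@H]2C)c1 | intermediate
13 | {[(4aS,5S,6R,8aR)-5-[(2-bromo-5-methoxy-3-methylphenyl)methyl]-5,6,8a-trimethyl-3,4,4a,5,6,7,8,8a-octahydronaphthalen-2-yl]oxy}trimethylsilane (cis-fused) | COc1cc(C)c(Br)c(C[C@]2(C)[C@@H]3CCC(O[Si](C)(C)C)=C[C@]3(C)CC[C@H]2C)c1 | intermediate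
14 | methyl prop-2-enoate (methyl acrylate) | C=CC(=O)OC | starting material
15 | lithium (4aS,5S,6R,8aR)-5-[(2-bromo-5-methoxy-3-methylphenyl)methyl]-5,6,8a-trimethyl-3,4,4a,5,6,7,8,8a-octahydronaphthalen-2-olate | COc1cc(C)c(Br)c(C[C@]2(C)[C@@H]3CCC([O-])=C[C@]3(C)CC[C@H]2C)c1.[Li+] | intermediate
16 | lithium ester enolate of 17 (enolate geometry not defined) | COc1cc(C)c(Br)c(C[C@]2(C)[C@@H]3CCC(=O)[C@@H](CC=C([O-])OC)[C@]3(C)CC[C@H]2C)c1.[Li+] | intermediate
17 | methyl 3-[(1S,4aS,5S,6R,8aR)-5-[(2-bromo-5-methoxy-3-methylphenyl)methyl]-5,6,8a-trimethyl-2-oxodecahydronaphthalen-1-yl]propanoate | COc1cc(C)c(Br)c(C[C@]2(C)[C@@H]3CCC(=O)[C@@H](CCC(=O)OC)[C@]3(C)CC[C@H]2C)c1 | intermediate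
18 | 2-bromo-2-methylpropanoyl bromide | CC(C)(Br)C(=O)Br | starting material
19 | dimethylketene (2-methylprop-1-en-1-one) | CC(C)=C=O | intermediate
20 | methyl 3-[(1'S,4a'S,5'S,6'R,8a'R)-5'-[(2-bromo-5-methoxy-3-methylphenyl)methyl]-3,3,5',6',8a'-pentamethyl-4-oxooctahydro-1'H-spiro[oxetane-2,2'-naphthalen]-1'-yl]propanoate (spiro carbon configuration not controlled; both epimers give 21) | COc1cc(C)c(Br)c(C[C@]2(C)[C@@H]3CCC4(OC(=O)C4(C)C)[C@@H](CCC(=O)OC)[C@]3(C)CC[C@H]2C)c1 | intermediate
21 | methyl 3-[(1S,4aS,5S,6R,8aR)-5-[(2-bromo-5-methoxy-3-methylphenyl)methyl]-5,6,8a-trimethyl-2-(propan-2-ylidene)decahydronaphthalen-1-yl]propanoate | COc1cc(C)c(Br)c(C[C@]2(C)[C@@H]3CCC(=C(C)C)[C@@H](CCC(=O)OC)[C@]3(C)CC[C@H]2C)c1 | intermediate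
22 | 3-[(1S,4aS,5S,6R,8aR)-5-[(2-hydroxy-5-methoxy-3-methylphenyl)methyl]-5,6,8a-trimethyl-2-(propan-2-ylidene)decahydronaphthalen-1-yl]propanoic acid | COc1cc(C)c(O)c(C[C@]2(C)[C@@H]3CCC(=C(C)C)[C@@H](CCC(=O)O)[C@]3(C)CC[C@H]2C)c1 | target

**Totals**
Total step count: 9. Longest linear sequence: 8 (steps 2 to 9, from 3).

**Three steps most likely to fail**

Step 8 (the proposed new step). The ketene may dimerise faster than it adds to the hindered ketone, or ZnBr2 may enolise the ketone. The fallback uses known chemistry and sets out from 17. The lithium enolate of phenyl 2-methylpropanoate (LiN(iPr)2, THF, −90 °C) adds to the C3 ketone, and the aldolate closes onto the phenyl ester to give the same spiro-β-lactone 20, this time isolated. Heating 20 with SiO2 at 140 °C loses CO2 and rejoins the route at 21. No new compound is made (F0).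

Step 5. The aldol closure onto the hindered ring-B ketone may be slow, and alkoxide can epimerise C10 to the epimer with H-10 trans to the C9 methyl, which is probably the more stable one. The fallback sets out from 8. MeLi (THF, 0 °C) unmasks the lithium enolate of the ring-B ketone F1. This is alkylated at C10 with 1,3-dichlorobut-2-ene (Wichterle reagent, same axial approach) to give the chlorobutenyl ketone F2. Cold 90% H2SO4 hydrolyses the vinyl chloride to diketone 11 and cyclodehydrates it in the same acid, rejoining the route at 12 without any alkoxide after C10 is set.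

Step 7. The lithium enolate is neopentylic and may add sluggishly or oligomerise the acrylate, and the ester enolate formed can equilibrate the kinetic C4 epimer. The fallback sets out from 13. A Lewis-acid Mukaiyama–Michael addition to acrolein (BF3·OEt2, CH2Cl2, −78 °C) gives the keto aldehyde F3. Pinnick oxidation (NaClO2, NaH2PO4, 2-methylbut-2-ene, t-BuOH/H2O) gives the keto acid F4. Me3SiCHN2 in MeOH/toluene then gives the methyl ester and rejoins the route at 17.

**Further compounds**
F1 | step 5 | lithium (3S,4R)-3-[(2-bromo-5-methoxy-3-methylphenyl)methyl]-3,4-dimethylcyclohex-1-en-1-olate | COc1cc(C)c(Br)c(C[C@]2(C)C=C([O-])CC[C@H]2C)c1.[Li+]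
F2 | step 5 | (2S,3S,4R)-3-[(2-bromo-5-methoxy-3-methylphenyl)methyl]-2-(3-chlorobut-2-en-1-yl)-3,4-dimethylcyclohexan-1-one | COc1cc(C)c(Br)c(C[C@]2(C)[C@@H](C(=O)CC[C@H]2C)CC=C(C)Cl)c1
F3 | step 7 | 3-[(1S,4aS,5S,6R,8aR)-5-[(2-bromo-5-methoxy-3-methylphenyl)methyl]-5,6,8a-trimethyl-2-oxodecahydronaphthalen-1-yl]propanal | COc1cc(C)c(Br)c(C[C@]2(C)[C@@H]3CCC(=O)[C@@H](CCC=O)[C@]3(C)CC[C@H]2C)c1
F4 | step 7 | 3-[(1S,4aS,5S,6R,8aR)-5-[(2-bromo-5-methoxy-3-methylphenyl)methyl]-5,6,8a-trimethyl-2-oxodecahydronaphthalen-1-yl]propanoic acid | COc1cc(C)c(Br)c(C[C@]2(C)[C@@H]3CCC(=O)[C@@H](CCC(=O)O)[C@]3(C)CC[C@H]2C)c1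
F0 | step 8 | none | none
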